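In a one-step world, pseudo-first-order with the rate proportional to [catalyst], the fraction of starting material left depends on time and catalyst through their product. Here you test that picture on the earlier runs, then use the part of it that survives.

| flask | starting material | catalyst | target | time |
|---|---|---|---|---|
| Thursday's | 150 mM | 1.50 mM |  |  |
| Friday's | 75.0 mM | 1.50 mM |  |  |
| Saturday's | 150 mM | 0.750 mM |  |  |
| Monday's | 150 mM | 1.50 mM | 75.0 mM |  |
| Sunday's | 150 mM | 0.430 mM |  | 5.5 min |

| run | time / min | [target] / mM |
|---|---|---|
| Thursday's run | 0.92 | 16.8 |
| Thursday's run | 1.8 | 29.3 |
| Thursday's run | 2.8 | 42.7 |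
| Thursday's run | 3.7 | 50.7 |
| Thursday's run | 4.6 | 58.9 |
| Thursday's run | 5.5 | 63.9 |
| Friday's run | 0.92 | 10.6 |
| Friday's run | 1.8 | 19.2 |
| Friday's run | 2.8 | 26.1 |
| Friday's run | 3.7 | 31.7 |
| Friday's run | 4.6 | 35.7 |
| Friday's run | 5.5 | 39.1 |
| Saturday's run | 0.92 | 9.4 |
| Saturday's run | 1.8 | 17.0 |
| Saturday's run | 2.8 | 25.2 |
| Saturday's run | 3.7 | 32.4 |
| Saturday's run | 4.6 | 36.8 |
| Saturday's run | 5.5 | 41.9 |
| Monday's run | 0.92 | 83.7 |
| Monday's run | 1.8 | 90.6 |
| Monday's run | 2.8 | 100.6 |
| Monday's run | 3.7 | 105.0 |
| Monday's run | 4.6 | 111.7 |
| Monday's run | 5.5 | 117.3 |

(standard deviation of a reading: 0.8 mM)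

- apparent order in [catalyst] of the starting rate, round the charge of the Thursday's run (the rate where two percent of its starting material have turned into target)
- apparent order in [starting material] of the starting rate, round the charge of the Thursday's run (the rate where two percent of its starting material have turned into target) (one fixed amount of target, the same in the runs compared)
- the Friday's run starts with 75.0 mM less of starting material than the Thursday's run, and with no target. Compared where both hold the same amount of starting material, once fifteen percent of what the Friday's run was charged with has turned into target, is the Friday's run faster, slower or alike (within a tenth)?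
- target in the Sunday's run at 5.5 min, as a share of the starting material charged
- which of these the readings show (a little impurity takes part of the catalyst at once / nothing beyond the main steps / the loaded catalyst dies / the product ties up the catalyst)

- Overall: starting material -> target, with catalyst as catalyst.
- Constant volume, constant temperature.
- What is held in complexes is read along with the free species.
- An order is taken over about fifteen percent of the charge, up and down.

The catalyst part survives. Saturday's flask, with 0.750 mM against Thursday's 1.50 mM, holds 41.9 mM of target at 5.5 min, and Thursday's flask held 42.7 mM at 2.8 min, about half that time. The gap is 0.800 mM, with a scatter of 0.8 mM on each reading.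

The rest fails. At 5.5 min Friday's flask has 47.9 % of its charge left, less than Thursday's 57.4 %, and Monday's flask, charged with 75.0 mM of target, has made 8.70 mM by 0.92 min where Thursday's flask has made 16.8 mM.

Sunday's flask has Thursday's charge of starting material and differs from it in catalyst, so the surviving part is what you need. Its time goes over to Thursday's clock by the ratio of the catalyst charges:

τ = 5.5 min × 0.430 mM / 1.50 mM = 1.58 min

This τ is the catalyst-time, the minutes of Thursday's run with the same product of catalyst and time.

Next, take ln(charge/left) at Thursday's two readings around τ, where the fraction left is the natural thing to interpolate: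

0.119 at 0.92 min, 0.217 at 1.8 min

at τ: 0.192, so made = 17.5 %

The weak link is that this rests on two readings, each scattered by 0.533 % of the charge. Saturday's flask gives an independent bracket, since Sunday's time is 3.15 min on its clock:

0.184 at 2.8 min, 0.243 at 3.7 min

at 3.15 min: 0.207, so made = 18.7 %

The mean of the two, 18.1 %, is my number.

The forecast, reasoning that “Sunday's 5.5 min scales to about 1.6 min of Thursday's run”, gave orders 0.95 and 0.62, Friday's flask faster, 17.8 % for Sunday's flask, and "the product ties up the catalyst".

The simulation gives orders 1.0 and 0.62, Friday's flask faster, 18.3 % for Sunday's flask, and "the product ties up the catalyst".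

    catalyst + starting material ⇌ catalyst-substrate complex (216.6 M⁻¹ min⁻¹, 8.760 min⁻¹)
    catalyst-substrate complex → target + catalyst (37.50 min⁻¹)
    catalyst + target ⇌ catalyst-product complex, settled at all times (29.60 M⁻¹)

At 1.58 min of catalyst-time, Sunday's flask stands at the 18.3 % just given, and the same conversion takes Saturday's quarter time of 4.78 min to 2.39 min, Thursday's 2.39 min. Thursday's and Saturday's flasks reach the same [target] at equal catalyst-time, so the curve that was read already holds the catalyst-product complex. Across different [target] the conversion breaks: at equal starting material, Friday's flask runs at 2.4 times Thursday's rate because catalyst and target associate to that complex, and without the association the ratio is 1.0.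

Readings and results come from a simulation on assumed constants; the scatter is artificial.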